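The time of reading was what I still had to choose: would a sample halfway, at 2.50 min, tell cedar, larch and maple apart, or had each flask to stand the whole 5.0 min?

all flasks: solid substrate 10 mM

|  | partner | temperature | remark | time |
|---|---|---|---|---|
| grey | 5.5 mM | 49 °C | run made earlier |  |
| blue | 8.2 mM | 57 °C | run made earlier |  |
| cedar | 11.0 mM |  | at 60 °C until 1.0 min, from then on at 45 °C | 5.0 min |
| larch | 11.0 mM | 60 °C |  | 5.0 min |
| maple | 11.0 mM | 45 °C |  | 5.0 min |

- grey (time / min: target / %): 1.50: 0; 3.00: 3; 5.00: 2; 6.00: 7; 8.00: 12; 10.0: 18
- blue (time / min: target / %): 0.500: 0; 0.833: 0; 1.33: 0; 2.00: 1; 4.00: 9; 6.00: 29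

(readings scatter by 2 percentage points)

- which flask leads in amount of target, in percent of the solid substrate charged ("all alike" within 1.5 percentage points) (cedar / larch / maple / all alike)
- how much target is there at the end, in percent of the solid substrate charged: cedar
- how much target is there at the end, in percent of the solid substrate charged: larch
- how much target is there at the end, in percent of the solid substrate charged: maple

- as a solid, counted per litre of solution: solid substrate
- at the start none of the solid substrate is in solution
- what has only dissolved of solid substrate counts as not reacted

Both earlier runs start flat, an induction period, with none of the solid substrate in solution at the start. Blue then climbed from 9% at 4.00 min to 29% at 6.00 min, which gives 2.89 as the lag exponent, the power of time by which target grows between two readings of one flask. Blue's target then stood at 2.90 mM, less than the 8.2 mM of partner charged in it, so I took the curve as still a rising power. But this is a reading, with a scatter of 2 percentage points on each point. Grey, from 7% at 6.00 min to 18% at 10.0 min, gives a flatter 1.85.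

By my reckoning, halving the time divides target by 7.41 at blue's exponent and by 3.61 at grey's. The forecast named larch as leader, with larch at 32% (23% to 43%), cedar at 8.5% (5.5% to 14%) and maple at 5.5% (3% to 9%), and it held that “Early target is therefore negligible”. Maple's 5.5% would fall halfway to between 0.742% and 1.53%, against that scatter of 2 points. So I chose to leave cedar, larch and maple the whole 5.0 min.

The flasks gave 28.4% in larch, 6.07% in cedar and 2.82% in maple, so larch led, as the forecast said.

    starting material → open intermediate (k = 0.0260 s⁻¹, Ea = 78.0 kJ mol⁻¹)
    partner → second intermediate (k = 0.00530 s⁻¹, Ea = 96.0 kJ mol⁻¹)
    open intermediate + second intermediate → target (k = 0.990 L mol⁻¹ s⁻¹, Ea = 57.0 kJ mol⁻¹)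
    solid substrate ⇌ starting material, rate k4*(cs4 - [starting material]) while solid is left; crystals form when [starting material] > cs4 (solubility = 4.30 mM, k = 0.00620 s⁻¹)
    (constants at 60 °C)

Carried back from its end value with blue's lag exponent, read as 2.89, the reckoning gave maple 0.380% of target at 2.50 min; maple held 0.289%. In the neighbouring flask, maple stopped at 80 s, the same reckoning gave 0.0618%, and that flask held 0.0298% of target.

The earlier runs and the new flask were generated by integration on assumed constants; noise was put on by code.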